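An easy step first: Z stands in excess over X, so X should fall like a first-order species (pseudo-first-order), with a half-life that scales inversely with [Z].

| setting | east | flask |
|---|---|---|
| X | 0.45 M | 0.30 M |
| Z | 3 equiv | 3.00 equiv |
| remark | run made earlier |  |
| time |  | 6.0 min |

east run (percent of the X charged)

| time / s | D / % | L / % |
|---|---|---|
| 10.0 | 23.8 | 0 |
| 15.0 | 32.4 | 1.2 |
| 20.0 | 38.8 | 0.6 |
| 30.0 | 48.8 | 0 |
| 40.0 | 56.1 | 1.3 |

(each reading ± 0.5 percentage points)

* equivalents of Z to X, everything else as given, that leave most D at 6.0 min
* the amount of D then, in percent of the X charged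
* the amount of D with the amounts as given

I read this half-life from the east run in two ways and scale it to the flask's charged [Z] of 0.900 M. The first reading, taking [Z] as charged, gives:

half-life = 0.638 min

I put that answer back in, because X used means Z used, so the reading saw a lower mean [Z]:

first reading, mean [Z] 1.30 M: half-life = 0.612 min

last reading, D and L counted, mean [Z] 1.22 M: half-life = 0.735 min

I call the early figure the X clock: the half-life of X at the flask's charged [Z], read nearest the start of the east run. The last reading gives a longer time, by a factor of 1.20, although the fall in [Z] is already counted. So the late figure cheats as a starting rate: it averages over a slowing that the east run shows and my scaling doesn't explain.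

I keep the late figure as the cautious one for the long haul. Even so, 8.16 of these half-lives fit into 6.0 min, which leaves 0.348 % of X. I therefore reckon on no plateau: D stands below the converted X by what L takes, and the east readings of L are too scattered to size that. More Z shortens a clock that is already shorter than 6.0 min, and it also speeds the second addition, which turns D into L, so I place the best near the charge.

The forecast, which differs from my reckoning, gives 4.5 equiv, 65 % and 62 %, holding that “More Z pushes the equilibrium up but drains faster”.

The flask gives 78.3 % of D, and the best is 78.6 % at 2.71 equiv.

    X ⇌ J (K = 0.720, k = 0.00950 s⁻¹)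
    L → Q (k = 4.40 × 10⁻⁶ s⁻¹)
    Z + D → L + G (k = 9.70 × 10⁻⁴ L mol⁻¹ s⁻¹)
    X + Z → D + G (k = 0.0220 L mol⁻¹ s⁻¹)
    L ⇌ E (K = 2.30, k = 0.0490 s⁻¹)

At 6.00 min this flask still holds 2.98 % of X, against my 0.348 %, beside 3.77 % of J. Near the end of one X clock, 0.612 min, at 0.600 min, this flask holds 41.8 % of D, 40.6 % of X and 16.9 % of J. With the same recipe at 0.51 M of X, the clock shortens to 0.360 min, so 16.7 clocks fit in, against 9.80 in this flask. That neighbour flask ends with 0.90 % of X, 8.28 % of L, 16.9 % of E and 72.4 % of D.

All runs stem from a simulated flask with constants of no real substance.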